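## Structural features

The target is a 2,3-dihydro-1-benzofuran: a benzene ring fused to a five-membered oxygen ring (O1, C2, C3, C3a, C7a). The benzene ring carries an acetyl group at C5 and a phenol at C6, hydrogen-bonded to each other; O1 is para and C3a meta to the acetyl carbon. C2 bears a 3-acetoxyprop-1-en-2-yl chain and C3 a benzylic oxygen acylated with (Z)-2-methylbut-2-enoic acid. The two stereocentres are adjacent, both R, and the C2 carbon substituent and the C3 oxygen are cis. The fragile points are these:
- the C3 ester is benzylic, para to the C6 oxygen and anti to C2–H, so ionisation to a quinone methide and elimination to the aromatic benzofuran are both open;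
- the Z ester drifts to the E (tiglate) isomer under nucleophilic catalysis;
- the allylic acetate and the enolisable methyl ketone limit the choice of bases and metals.

The real difficulty is to set the cis C2/C3 pair in one absolute sense on a ring that aromatises easily, and then to place two different acyl groups on two hydroxyls. The key step uses the fact that O–C3–C2–C(=CH2) is a homoallylic alcohol. C3 (benzylic, oxygen-bearing) and C2 (bearing O1 and the propen-2-yl carbon) are the carbons joined by a [2,3]-Wittig shift of a benzyl allyl ether whose allyl terminus is an aryl enol ether carbon. The dihydrofuran ring is what is left when the eight-membered ether contracts.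

## Logic of the disconnections

25 to 23. Only protecting groups are removed last: the two ketal C–O bonds and the O–Si bond. This keeps the enolisable ketone and the acidic phenol masked through every basic step and leaves one deprotection operation. The demand is that the ketal be hydrolysed first, so that the ring is deactivated by the acetyl group before the phenol is freed with buffered fluoride.

23 to 20 and 21. The C3 O–acyl bond is cut. The Z ester is the most isomerisation-prone group and is therefore introduced as late as possible, from commercial 21. The forward acylation of a hindered secondary benzylic alcohol must avoid nucleophilic catalysts and heat.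

20 to 19 to 18. The primary O–acetyl bond and then the allylic C–O bond are cut, leaving a plain propen-2-yl group. This reduces the side chain to the group that a [2,3]-shift delivers directly. The demands are an allylic oxidation that chooses the methyl group over the C2 methine, and an acetylation that chooses the primary over the secondary hydroxyl.

18 to 16. The C2–C3 bond is cut and the C3 oxygen is reconnected to the terminal alkene carbon. Both stereocentres and the five-membered ring disappear, and an achiral eight-membered cyclic enol ether remains. The forward step must deprotonate the benzylic OCH2 group enantioselectively and rearrange before the carbanion inverts or shifts otherwise.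

16 to 15. The O1–C2 (aryl–O–vinyl) bond is cut to a phenol and a Z vinyl iodide in one chain. The Z geometry, fixed in an acyclic fragment, is what allows the medium ring to form. The forward step needs a copper-catalysed C–O coupling that retains alkene geometry and outruns oligomerisation.

15 to 13 to 8 and 12. The phenol protecting group is restored and the benzylic ether C–O bond is cut into a benzylic alcohol and an allylic bromide. The phenol must be masked while the alkoxide is alkylated, and the mask must later leave without acid (ketal), fluoride (aryl silyl ether), zerovalent palladium or hydrogen (vinyl iodide), or an oxidant (electron-rich benzyl ether).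

12 to 11 to 9. The C–Br bond, then the C–CH3 and C–I bonds across the alkene are cut back to a three-carbon alkyne. The demand is an anti addition of methyl and metal that places iodine cis to the CH2O group.

8 to 4 to 3 to 2 to 1. The aryl–CH2OH bond is cut to the aryl bromide, then the ketal, the silyl ether and the alkoxymethyl ether are removed in turn. The two phenols of 1 differ in acidity, so they can be protected one after the other. The organolithium step requires that the ketone is already a ketal, and that the oxygen ortho to the metalated carbon carries no silyl group.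

## Other disconnections considered

Alternative 1: The cut is the O1–C2 bond combined with a 1,2-shift, so that the propen-2-yl carbon becomes the gem-dimethyl carbon of a chroman. In the forward step the C3 hydroxyl of (3R,4R)-6-acetyl-7-[(tert-butyldimethylsilyl)oxy]-3-hydroxy-2,2-dimethyl-3,4-dihydro-2H-chromen-4-yl (2Z)-2-methylbut-2-enoate A2 is triflated (Tf2O, 2,6-lutidine). The ring oxygen moves from the quaternary carbon to C3 with inversion, and the tertiary cation loses a methyl proton to give (2R,3R)-5-acetyl-6-[(tert-butyldimethylsilyl)oxy]-2-(prop-1-en-2-yl)-2,3-dihydro-1-benzofuran-3-yl (2Z)-2-methylbut-2-enoate A3.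
- In its favour: A2 would follow in two operations from the chromene 1-[7-[(tert-butyldimethylsilyl)oxy]-2,2-dimethyl-2H-chromen-6-yl]ethanone A1, by asymmetric cis-dihydroxylation (OsO4 with a cinchona ligand) and acylation of the benzylic hydroxyl with 21. No strong base is used, so the ketone needs no protection. Inversion at one centre and retention at the other carry the cis relationship of A2 into A3.
- Against it: the shift needs the leaving group antiperiplanar to the O1–C2 ring bond (pseudo-equatorial). The pseudo-axial conformer instead aligns a C2 methyl group and, in the cis series, the benzylic C4–H, so methyl migration and elimination to an enol ester would compete. Cis-disubstituted chromenes are mediocre substrates for asymmetric dihydroxylation. The allylic oxidation would still be needed, now on A3, which already carries the Z ester and a free methyl ketone.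
- Comparison: structurally both plans make the dihydrofuran by contracting a larger oxygen ring. Mechanistically this one is cationic and creates only C2, whereas the chosen anionic shift creates both centres at once from an achiral precursor. In step economy the alternative is the better plan (roughly eight steps against fourteen). In the source of absolute configuration (an external chiral reagent) the two are equal. The chosen plan is preferred because its oxidation precedes the sensitive ester.

Alternative 2: The cut is the bond from C2 to the future propen-2-yl carbon, with that carbon tied to the C3 oxygen in a temporary lactone. In the forward step Rh2(OAc)4 decomposes (3R)-5-(2-methyl-1,3-dioxolan-2-yl)-6-[(triisopropylsilyl)oxy]-2,3-dihydro-1-benzofuran-3-yl 2-diazo-2-(diethoxyphosphoryl)acetate A4. The rhodium carbene inserts into the C2–H bond next to O1 to give cis-fused diethyl [(3R,3aS,8bR)-7-(2-methyl-1,3-dioxolan-2-yl)-2-oxo-6-[(triisopropylsilyl)oxy]-3,3a-dihydro-2H,8bH-furo[3,2-b][1]benzofuran-3-yl]phosphonate A5. Horner–Wadsworth–Emmons olefination of A5 with formaldehyde would give the methylene lactone A7 of alternative 3, and hydride reduction of that lactone would give 19.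
- In its favour: insertion into a C–H bond activated by an ether oxygen with closure of a five-membered ring is the preferred mode of such carbenes. The cis fusion is enforced by the tether. The one stereocentre of A4 would come from a catalytic asymmetric ketone reduction. The side chain arrives at the right oxidation level, so no allylic oxidation is needed.
- Against it: the carbene hangs on a benzylic oxygen of a very electron-rich arene, so attack on the ring at C4 and oxonium ylide formation at O1 would compete. The benzylic diazo ester is itself a leaving group. Five operations (acylation, diazo transfer, insertion, olefination, reduction) are spent to reach 19.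
- Comparison: the alternative is the better plan in predictability of absolute configuration and in avoiding SeO2. It is equal in protecting groups and in the geometric origin of the cis relationship (a cis-fused bicyclic transition state in both). It is worse in step count and in chemoselectivity of the bond-forming event.

Alternative 3: The cut is the C3–O bond, made last by oxidation of a benzylic C–H bond. In the forward step DDQ abstracts hydride from C3 of 2-[(2S)-5-(2-methyl-1,3-dioxolan-2-yl)-6-[(triisopropylsilyl)oxy]-2,3-dihydro-1-benzofuran-2-yl]prop-2-enoic acid A6, which has the same spatial arrangement at C2 as 25. The para oxygen stabilises the cation, and the carboxyl group closes cis-fused (3aR,8bR)-3-methylidene-7-(2-methyl-1,3-dioxolan-2-yl)-6-[(triisopropylsilyl)oxy]-3a,8b-dihydrofuro[3,2-b][1]benzofuran-2(3H)-one A7. Reduction of A7 would give 19.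
- In its favour: C3 needs no earlier functional group. The cis fusion is enforced. Only C2 needs external control. The side chain is already oxidised.
- Against it: the C3 cation can lose the C2 proton and aromatise to the benzofuran, which is the natural fate of this ring system. A silyloxy group is a weak donor for hydride abstraction. The ketal and the acrylic acid must tolerate DDQ. A6 needs an enantioselective synthesis of its own.
- Comparison: the alternative is the better plan in oxidation-state economy and equal in the way the cis relationship arises. Mechanistically it passes through the very cation that the chosen route avoids, and this is the reason it was not chosen.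

Key step: step 10

Remark on the structures: the descriptors were checked against the line notations. Target and rearrangement product are (2R,3R) with the C2 carbon substituent and the C3 oxygen cis, the enol ether of the precursor is Z, and the ester is the Z isomer. Nothing needed correction. Atom labels in the key step follow the benzodioxocine numbering (O1, C2, C3, C4, O5, C6).

Remark on the design: the precursor 16 is used as drawn (dioxolane and triisopropylsilyl ether). The way to it is designed around three points.
- The phenol that becomes O1 is carried as a methoxymethyl ether, not a silyl ether. A silyl group there would migrate to the ortho aryllithium and to the neighbouring benzylic alkoxide.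
- An allyl or benzyl ether there would need zerovalent palladium or hydrogen in the presence of the vinyl iodide, so the methoxymethyl group is removed under aprotic silyl triflate conditions.
- The ketone is ketalised before any organolithium is used.

Remark on the base: no particular antipode of the lithium amide is written for step 10. The sense of its choice between the enantiotopic hydrogens cannot be derived from first principles. Both antipodes are equally available, and the one found to lead to the (2R,3R) series is to be used.

## Route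

Step 1
Reactants: 1 1-(5-bromo-2,4-dihydroxyphenyl)ethanone
Product: 2 1-[5-bromo-2-hydroxy-4-(methoxymethoxy)phenyl]ethanone
Conditions: MOMCl (1.1 equiv), K2CO3, acetone, 0 °C → rt
Reagents that add atoms: chloromethyl methyl ether, COCCl
Why: Williamson-type O-alkylation; the 4-hydroxyl (para to the acetyl group, not chelated) is the more acidic and more nucleophilic phenol, whereas the 2-hydroxyl is held in a hydrogen bond to the carbonyl group.

Step 2
Reactants: 2 1-[5-bromo-2-hydroxy-4-(methoxymethoxy)phenyl]ethanone
Product: 3 1-[5-bromo-4-(methoxymethoxy)-2-[(triisopropylsilyl)oxy]phenyl]ethanone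
Conditions: i-Pr3SiOTf, 2,6-lutidine, CH2Cl2, 0 °C
Reagents that add atoms: triisopropylsilyl trifluoromethanesulfonate, CC(C)[Si](C(C)C)(C(C)C)OS(=O)(=O)C(F)(F)F
Why: O-silylation of the chelated phenol needs the silyl triflate; 2,6-lutidine is too weak a base to make the silyl enol ether of the methyl ketone, and the bulky silyl group is chosen because it must later survive carbonate at 90 °C and amide bases.

Step 3
Reactants: 3 1-[5-bromo-4-(methoxymethoxy)-2-[(triisopropylsilyl)oxy]phenyl]ethanone
Product: 4 2-[5-bromo-4-(methoxymethoxy)-2-[(triisopropylsilyl)oxy]phenyl]-2-methyl-1,3-dioxolane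
Conditions: Me3SiOCH2CH2OSiMe3, Me3SiOTf (5 mol%), CH2Cl2, −78 → −20 °C; pyridine quench
Reagents that add atoms: 1,2-bis(trimethylsilyloxy)ethane, C[Si](C)(C)OCCO[Si](C)(C)C
Why: Noyori ketalisation runs under aprotic conditions at low temperature and so spares the aryl methoxymethyl and silyl ethers; the dioxolane removes the enolisable ketone before organolithium and amide bases are used.

Step 4
Reactants: 4 2-[5-bromo-4-(methoxymethoxy)-2-[(triisopropylsilyl)oxy]phenyl]-2-methyl-1,3-dioxolane
Product: 8 {2-(methoxymethoxy)-5-(2-methyl-1,3-dioxolan-2-yl)-4-[(triisopropylsilyl)oxy]phenyl}methanol, via aryllithium 5 (not isolated), via lithium hemiaminal alkoxide 6 (not isolated), via benzaldehyde 7 (not isolated)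
Conditions: n-BuLi, THF, −78 °C; DMF, −78 → 0 °C; then MeOH, NaBH4, 0 °C
Reagents that add atoms: N,N-dimethylformamide, CN(C)C=O
Why: Bromine–lithium exchange is faster than any deprotonation at −78 °C and gives an aryllithium held by the ortho methoxymethoxy group (the silyloxy group is para, so no 1,3-silyl shift is possible); Bouveault formylation and borohydride reduction in the same flask give the benzylic alcohol.

Step 5
Reactants: 9 prop-2-yn-1-ol
Product: 11 (2Z)-3-iodo-2-methylprop-2-en-1-ol, via alkenylmagnesium alkoxide 10 (not isolated)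
Conditions: MeMgBr (2.5 equiv), CuI (10 mol%), Et2O, −10 °C → rt; I2, −10 °C → rt; 1 M HCl
Reagents that add atoms: methylmagnesium bromide, C[Mg]Br; iodine, II
Why: Copper-catalysed carbomagnesiation of the propargylic magnesium alkoxide is an anti addition through a five-membered oxamagnesacycle, so magnesium, and after iodinolysis with retention iodine, lies cis to the CH2O group (Z).

Step 6
Reactants: 11 (2Z)-3-iodo-2-methylprop-2-en-1-ol
Product: 12 (1Z)-3-bromo-1-iodo-2-methylprop-1-ene
Conditions: CBr4, PPh3, CH2Cl2, 0 °C
Reagents that add atoms: tetrabromomethane, BrC(Br)(Br)Br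
Why: Appel reaction; the primary allylic alcohol becomes the bromide under neutral conditions without change to the vinyl iodide or its geometry.

Step 7
Reactants: 8 {2-(methoxymethoxy)-5-(2-methyl-1,3-dioxolan-2-yl)-4-[(triisopropylsilyl)oxy]phenyl}methanol; 12 (1Z)-3-bromo-1-iodo-2-methylprop-1-ene
Product: 13 2-[5-({[(2Z)-3-iodo-2-methylprop-2-en-1-yl]oxy}methyl)-4-(methoxymethoxy)-2-[(triisopropylsilyl)oxy]phenyl]-2-methyl-1,3-dioxolane
Conditions: NaH, THF, 0 °C; 12, Bu4NI (10 mol%), 0 °C → rt
Reagents that add atoms: none
Why: Williamson ether synthesis between the sodium alkoxide of a primary benzylic alcohol and a primary allylic bromide; the silyl ether is para to the alkoxide-bearing carbon and cannot migrate to it.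

Step 8
Reactants: 13 2-[5-({[(2Z)-3-iodo-2-methylprop-2-en-1-yl]oxy}methyl)-4-(methoxymethoxy)-2-[(triisopropylsilyl)oxy]phenyl]-2-methyl-1,3-dioxolane
Product: 15 2-({[(2Z)-3-iodo-2-methylprop-2-en-1-yl]oxy}methyl)-4-(2-methyl-1,3-dioxolan-2-yl)-5-[(triisopropylsilyl)oxy]phenol, via aryl trimethylsilyl ether 14 (not isolated)
Conditions: Me3SiOTf (2 equiv), 2,2'-bipyridyl (3 equiv), CH2Cl2, 0 °C → rt; then H2O
Reagents that add atoms: none
Why: The silyl triflate–2,2'-bipyridyl pair transfers the alkoxymethyl group of an aryl methoxymethyl ether to the pyridine nitrogen and leaves an aryl trimethylsilyl ether that water cleaves; the medium is aprotic and the Lewis acid is attenuated by the base, conditions under which ketals are known to persist, and the vinyl iodide and the hindered silyl ether are inert.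

Step 9
Reactants: 15 2-({[(2Z)-3-iodo-2-methylprop-2-en-1-yl]oxy}methyl)-4-(2-methyl-1,3-dioxolan-2-yl)-5-[(triisopropylsilyl)oxy]phenol
Product: 16 (Z)-3-methyl-8-(2-methyl-1,3-dioxolan-2-yl)-9-[(triisopropylsilyl)oxy]-4H,6H-1,5-benzodioxocine
Conditions: CuI (10 mol%), 3,4,7,8-tetramethyl-1,10-phenanthroline (20 mol%), Cs2CO3, toluene, 90 °C, 0.005 M
Reagents that add atoms: none
Why: Ullmann-type copper-catalysed O-vinylation of a phenol by a vinyl iodide with retention of alkene geometry; the Z alkene and the ortho-disposed arene hold both reacting ends on the same side, so the eight-membered ring can close at high dilution, and the other phenol is masked.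

Step 10
Reactants: 16 (Z)-3-methyl-8-(2-methyl-1,3-dioxolan-2-yl)-9-[(triisopropylsilyl)oxy]-4H,6H-1,5-benzodioxocine
Product: 18 (2R,3R)-5-(2-methyl-1,3-dioxolan-2-yl)-2-(prop-1-en-2-yl)-6-[(triisopropylsilyl)oxy]-2,3-dihydro-1-benzofuran-3-ol, via 6-lithio benzodioxocine 17 (not isolated)
Conditions: LiN[CH(CH3)C6H5]2 (2 equiv, from the C2-symmetric amine and n-BuLi; whichever enantiomer delivers 18), THF, −78 → −20 °C; H2O
Reagents that add atoms: none
Why: Proposed new method: the chiral lithium amide removes one of the two enantiotopic hydrogens at C6, the only position activated by both an aryl group and an ether oxygen, to give the α-oxy benzyllithium 17. C6 then bonds to the enol ether carbon C2 while the O5–C4 bond breaks and the double bond moves to C3=C4, a concerted suprafacial six-electron [2,3]-sigmatropic (Wittig) shift driven by the change from carbanion to alkoxide and by relief of medium-ring strain. The closest known reaction type is the ring-contracting [2,3]-Wittig rearrangement of macrocyclic allyl and propargyl ethers induced by chiral lithium amides, together with enantioselective [2,3]-Wittig shifts of acyclic benzyl allyl ethers; a benzo-fused eight-membered ring with an enol ether terminus has no precedent. The five-membered ring closes transannularly in a 5-exo-trig mode (C6 onto C2, with C3 left outside the new ring). The relative configuration follows from the transition state: the five reacting atoms and the forming ring share the new bond in a cis-fused bicyclo[3.3.0] array, which places the C3 oxygen and the propen-2-yl carbon cis, and the ring locks the enol ether as Z so that no competing geometry exists. The absolute configuration is set by the amide's choice of benzylic hydrogen, provided 17 rearranges faster than it inverts, which the enforced proximity of C2 favours. The step needs benzylic over allylic (C4) or aryl deprotonation, secured by the double activation of C6–H and the low kinetic basicity of a hindered amide towards aryl C–H, and [2,3] over [1,2] migration, secured by low temperature and the transannular geometry.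

Step 11
Reactants: 18 (2R,3R)-5-(2-methyl-1,3-dioxolan-2-yl)-2-(prop-1-en-2-yl)-6-[(triisopropylsilyl)oxy]-2,3-dihydro-1-benzofuran-3-ol
Product: 19 (2R,3R)-2-(3-hydroxyprop-1-en-2-yl)-5-(2-methyl-1,3-dioxolan-2-yl)-6-[(triisopropylsilyl)oxy]-2,3-dihydro-1-benzofuran-3-ol
Conditions: SeO2 (0.3 equiv), t-BuOOH (2 equiv, in decane), CH2Cl2, 0 °C → rt
Reagents that add atoms: tert-butyl hydroperoxide, CC(C)(C)OO; selenium dioxide, O=[Se]=O
Why: Allylic oxidation with SeO2 (ene reaction, then [2,3]-shift of the allylseleninic acid) on a 1,1-disubstituted alkene takes place at the methyl group and not at the hindered, oxygen-bearing C2 methine; t-BuOOH keeps selenium catalytic and the medium anhydrous so that the ketal holds.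

Step 12
Reactants: 19 (2R,3R)-2-(3-hydroxyprop-1-en-2-yl)-5-(2-methyl-1,3-dioxolan-2-yl)-6-[(triisopropylsilyl)oxy]-2,3-dihydro-1-benzofuran-3-ol
Product: 20 2-[(2R,3R)-3-hydroxy-5-(2-methyl-1,3-dioxolan-2-yl)-6-[(triisopropylsilyl)oxy]-2,3-dihydro-1-benzofuran-2-yl]prop-2-en-1-yl acetate
Conditions: AcCl (1.05 equiv), 2,4,6-collidine, CH2Cl2, −78 °C
Reagents that add atoms: acetyl chloride, CC(Cl)=O
Why: Kinetic acylation; the primary allylic hydroxyl reacts with one equivalent of acetyl chloride at −78 °C much faster than the secondary benzylic hydroxyl, which is flanked by the cis C2 substituent.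

Step 13
Reactants: 20 2-[(2R,3R)-3-hydroxy-5-(2-methyl-1,3-dioxolan-2-yl)-6-[(triisopropylsilyl)oxy]-2,3-dihydro-1-benzofuran-2-yl]prop-2-en-1-yl acetate; 21 (2Z)-2-methylbut-2-enoic acid (angelic acid)
Product: 23 (2R,3R)-2-[3-(acetyloxy)prop-1-en-2-yl]-5-(2-methyl-1,3-dioxolan-2-yl)-6-[(triisopropylsilyl)oxy]-2,3-dihydro-1-benzofuran-3-yl (2Z)-2-methylbut-2-enoate, via mixed anhydride 22 (not isolated)
Conditions: 21, 2,4,6-Cl3C6H2COCl, Et3N, THF, rt; then 20 as its lithium alkoxide (LiN(SiMe3)2, THF, −78 °C), −78 → 0 °C
Reagents that add atoms: none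
Why: Yamaguchi-type mixed anhydride acylation; the lithium alkoxide attacks the unhindered carbonyl group of the mixed anhydride at low temperature, and because no nucleophilic catalyst and no heating are used, neither Z-to-E isomerisation of the acyl group nor elimination across C2–C3 is expected.

Step 14
Reactants: 23 (2R,3R)-2-[3-(acetyloxy)prop-1-en-2-yl]-5-(2-methyl-1,3-dioxolan-2-yl)-6-[(triisopropylsilyl)oxy]-2,3-dihydro-1-benzofuran-3-yl (2Z)-2-methylbut-2-enoate
Product: 25 (2R,3R)-5-acetyl-2-[3-(acetyloxy)prop-1-en-2-yl]-6-hydroxy-2,3-dihydro-1-benzofuran-3-yl (2Z)-2-methylbut-2-enoate, via silyloxy ketone 24 (not isolated)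
Conditions: 1 M aq. HCl (0.2 equiv), THF, rt; then Bu4NF–AcOH (1:1), 0 °C
Reagents that add atoms: water, O
Why: Acid-catalysed hydrolysis of the electron-rich aryl ketal is fast and first restores the acetyl group, which deactivates the ring towards benzylic ionisation; buffered fluoride then cleaves the aryl silyl ether, now activated by the ortho carbonyl group, without forming a free phenoxide.

## Compound list

1 | 1-(5-bromo-2,4-dihydroxyphenyl)ethanone | CC(=O)c1cc(Br)c(O)cc1O | starting material
2 | 1-[5-bromo-2-hydroxy-4-(methoxymethoxy)phenyl]ethanone | CC(=O)c1cc(Br)c(OCOC)cc1O | intermediate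
3 | 1-[5-bromo-4-(methoxymethoxy)-2-[(triisopropylsilyl)oxy]phenyl]ethanone | CC(=O)c1cc(Br)c(OCOC)cc1O[Si](C(C)C)(C(C)C)C(C)C | intermediate
4 | 2-[5-bromo-4-(methoxymethoxy)-2-[(triisopropylsilyl)oxy]phenyl]-2-methyl-1,3-dioxolane | CC1(c2cc(Br)c(OCOC)cc2O[Si](C(C)C)(C(C)C)C(C)C)OCCO1 | intermediate
5 | {2-(methoxymethoxy)-5-(2-methyl-1,3-dioxolan-2-yl)-4-[(triisopropylsilyl)oxy]phenyl}lithium | COCOc1cc(O[Si](C(C)C)(C(C)C)C(C)C)c(C2(C)OCCO2)cc1[Li] | intermediate
6 | lithium (dimethylamino){2-(methoxymethoxy)-5-(2-methyl-1,3-dioxolan-2-yl)-4-[(triisopropylsilyl)oxy]phenyl}methanolate (racemic at the new carbon) | COCOc1cc(O[Si](C(C)C)(C(C)C)C(C)C)c(C2(C)OCCO2)cc1C(O[Li])N(C)C | intermediate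
7 | 2-(methoxymethoxy)-5-(2-methyl-1,3-dioxolan-2-yl)-4-[(triisopropylsilyl)oxy]benzaldehyde | COCOc1cc(O[Si](C(C)C)(C(C)C)C(C)C)c(C2(C)OCCO2)cc1C=O | intermediate
8 | {2-(methoxymethoxy)-5-(2-methyl-1,3-dioxolan-2-yl)-4-[(triisopropylsilyl)oxy]phenyl}methanol | COCOc1cc(O[Si](C(C)C)(C(C)C)C(C)C)c(C2(C)OCCO2)cc1CO | intermediate
9 | prop-2-yn-1-ol | C#CCO | starting material
10 | bromo{(1Z)-3-[(bromomagnesio)oxy]-2-methylprop-1-en-1-yl}magnesium | C/C(CO[Mg]Br)=C/[Mg]Br | intermediate
11 | (2Z)-3-iodo-2-methylprop-2-en-1-ol | C/C(CO)=C/I | intermediate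
12 | (1Z)-3-bromo-1-iodo-2-methylprop-1-ene | C/C(CBr)=C/I | intermediate
13 | 2-[5-({[(2Z)-3-iodo-2-methylprop-2-en-1-yl]oxy}methyl)-4-(methoxymethoxy)-2-[(triisopropylsilyl)oxy]phenyl]-2-methyl-1,3-dioxolane | COCOc1cc(O[Si](C(C)C)(C(C)C)C(C)C)c(C2(C)OCCO2)cc1COC/C(C)=C\I | intermediate
14 | 2-[5-({[(2Z)-3-iodo-2-methylprop-2-en-1-yl]oxy}methyl)-2-[(triisopropylsilyl)oxy]-4-[(trimethylsilyl)oxy]phenyl]-2-methyl-1,3-dioxolane | C[Si](C)(C)Oc1cc(O[Si](C(C)C)(C(C)C)C(C)C)c(C2(C)OCCO2)cc1COC/C(C)=C\I | intermediate
15 | 2-({[(2Z)-3-iodo-2-methylprop-2-en-1-yl]oxy}methyl)-4-(2-methyl-1,3-dioxolan-2-yl)-5-[(triisopropylsilyl)oxy]phenol | Oc1cc(O[Si](C(C)C)(C(C)C)C(C)C)c(C2(C)OCCO2)cc1COC/C(C)=C\I | intermediate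
16 | (Z)-3-methyl-8-(2-methyl-1,3-dioxolan-2-yl)-9-[(triisopropylsilyl)oxy]-4H,6H-1,5-benzodioxocine | C/C1=C/Oc2cc(O[Si](C(C)C)(C(C)C)C(C)C)c(C3(C)OCCO3)cc2COC1 | intermediate
17 | [(2Z)-3-methyl-8-(2-methyl-1,3-dioxolan-2-yl)-9-[(triisopropylsilyl)oxy]-4H,6H-1,5-benzodioxocin-6-yl]lithium (configuration at C6 set by the base, not assigned) | C/C1=C/Oc2cc(O[Si](C(C)C)(C(C)C)C(C)C)c(C3(C)OCCO3)cc2C([Li])OC1 | intermediate
18 | (2R,3R)-5-(2-methyl-1,3-dioxolan-2-yl)-2-(prop-1-en-2-yl)-6-[(triisopropylsilyl)oxy]-2,3-dihydro-1-benzofuran-3-ol | C=C(C)[C@H]1Oc2cc(O[Si](C(C)C)(C(C)C)C(C)C)c(C3(C)OCCO3)cc2[C@H]1O | intermediate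
19 | (2R,3R)-2-(3-hydroxyprop-1-en-2-yl)-5-(2-methyl-1,3-dioxolan-2-yl)-6-[(triisopropylsilyl)oxy]-2,3-dihydro-1-benzofuran-3-ol | C=C(CO)[C@H]1Oc2cc(O[Si](C(C)C)(C(C)C)C(C)C)c(C3(C)OCCO3)cc2[C@H]1O | intermediate
20 | 2-[(2R,3R)-3-hydroxy-5-(2-methyl-1,3-dioxolan-2-yl)-6-[(triisopropylsilyl)oxy]-2,3-dihydro-1-benzofuran-2-yl]prop-2-en-1-yl acetate | C=C(COC(C)=O)[C@H]1Oc2cc(O[Si](C(C)C)(C(C)C)C(C)C)c(C3(C)OCCO3)cc2[C@H]1O | intermediate
21 | (2Z)-2-methylbut-2-enoic acid (angelic acid) | C/C=C(/C)C(=O)O | starting material
22 | (2Z)-2-methylbut-2-enoic 2,4,6-trichlorobenzoic anhydride | C/C=C(/C)C(=O)OC(=O)c1c(Cl)cc(Cl)cc1Cl | intermediate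
23 | (2R,3R)-2-[3-(acetyloxy)prop-1-en-2-yl]-5-(2-methyl-1,3-dioxolan-2-yl)-6-[(triisopropylsilyl)oxy]-2,3-dihydro-1-benzofuran-3-yl (2Z)-2-methylbut-2-enoate | C=C(COC(C)=O)[C@H]1Oc2cc(O[Si](C(C)C)(C(C)C)C(C)C)c(C3(C)OCCO3)cc2[C@H]1OC(=O)/C(C)=C\C | intermediate
24 | (2R,3R)-5-acetyl-2-[3-(acetyloxy)prop-1-en-2-yl]-6-[(triisopropylsilyl)oxy]-2,3-dihydro-1-benzofuran-3-yl (2Z)-2-methylbut-2-enoate | C=C(COC(C)=O)[C@H]1Oc2cc(O[Si](C(C)C)(C(C)C)C(C)C)c(C(C)=O)cc2[C@H]1OC(=O)/C(C)=C\C | intermediate
25 | (2R,3R)-5-acetyl-2-[3-(acetyloxy)prop-1-en-2-yl]-6-hydroxy-2,3-dihydro-1-benzofuran-3-yl (2Z)-2-methylbut-2-enoate | C=C(COC(C)=O)[C@H]1Oc2cc(O)c(C(C)=O)cc2[C@H]1OC(=O)/C(C)=C\C | target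

## Step count and least certain steps

Total step count: 14. Longest linear sequence: 12 (steps 1–4 and 7–14). Steps 5 and 6 form a two-step branch that joins at step 7.

Step 10 (key step). Deprotonation may be too slow at low temperature, because the para silyloxy group lowers the benzylic acidity. Removal of an allylic hydrogen at C4 followed by a [1,2]-shift may compete. Inversion of the benzyllithium before rearrangement would erode the enantiomeric purity.

The fallback uses known chemistry. It sets out from 7, which is isolated when the borohydride addition of step 4 is left out, and comes back at 18. The methoxymethyl group is removed as in step 8 to give 2-hydroxy-5-(2-methyl-1,3-dioxolan-2-yl)-4-[(triisopropylsilyl)oxy]benzaldehyde F1. O-Alkylation with chloroacetone (K2CO3, acetone, rt) gives 5-(2-methyl-1,3-dioxolan-2-yl)-2-(2-oxopropoxy)-4-[(triisopropylsilyl)oxy]benzaldehyde F2. A proline-catalysed intramolecular aldol addition (5-enolexo; the antipode of proline that leads to the required series, DMF, rt) should close the dihydrofuran ring as the cis aldol 1-[(2S,3R)-3-hydroxy-5-(2-methyl-1,3-dioxolan-2-yl)-6-[(triisopropylsilyl)oxy]-2,3-dihydro-1-benzofuran-2-yl]ethanone F3. Non-basic methylenation of the ketone with Cp2TiMe2 (toluene, 65 °C) should then give 18. The descriptor at C2 changes from S to R only because the substituent priorities change.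

Step 9. Intermolecular coupling may outrun closure of the eight-membered ring, and carbonate at 90 °C may slowly remove the aryl silyl group.

The fallback closes the ring by metathesis at C2=C3 instead of C–O coupling. It sets out from 8 and comes back at 16. Alkylation of 8 with 3-chloro-2-methylprop-1-ene (NaH, THF) gives 2-[4-(methoxymethoxy)-5-{[(2-methylprop-2-en-1-yl)oxy]methyl}-2-[(triisopropylsilyl)oxy]phenyl]-2-methyl-1,3-dioxolane F4. Removal of the methoxymethyl group as in step 8 gives 4-(2-methyl-1,3-dioxolan-2-yl)-2-{[(2-methylprop-2-en-1-yl)oxy]methyl}-5-[(triisopropylsilyl)oxy]phenol F5. O-Vinylation of the phenol (Cu(OAc)2, 2,4,6-trivinylcyclotriboroxane–pyridine complex, pyridine, CH2Cl2, air) gives 2-[4-(ethenyloxy)-5-{[(2-methylprop-2-en-1-yl)oxy]methyl}-2-[(triisopropylsilyl)oxy]phenyl]-2-methyl-1,3-dioxolane F6. Ring-closing metathesis of the enol ether with Mo(=CHCMe2Ph)(=N-2,6-iPr2C6H3)[OCMe(CF3)2]2 (benzene, 60 °C) should give 16, in which the ring allows only the Z alkene.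

Step 8. The silyl triflate may ionise the electron-rich benzylic ether, or open the ketal, in competition with the transfer of the alkoxymethyl group.

The fallback unmasks the phenol before the acid-sensitive benzylic ether exists. It sets out from 8 and comes back at 15. The same silyl triflate–2,2'-bipyridyl treatment applied to 8 gives 2-(hydroxymethyl)-4-(2-methyl-1,3-dioxolan-2-yl)-5-[(triisopropylsilyl)oxy]phenol F7. Its disodium salt (NaH, 2.2 equiv, THF, 0 °C) is alkylated with one equivalent of 12 at the more basic alkoxide oxygen, the phenoxide being a poor nucleophile in THF, to give 15.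

Step 11. Over-oxidation to the enal and acid-induced loss of the ketal are the likely losses, and the conversion of a 1,1-disubstituted alkene may be slow.

The fallback sets out from 18 and comes back at 19. Epoxidation of the propen-2-yl group (mCPBA, NaHCO3, CH2Cl2, 0 °C) gives (2S,3R)-2-(2-methyloxiran-2-yl)-5-(2-methyl-1,3-dioxolan-2-yl)-6-[(triisopropylsilyl)oxy]-2,3-dihydro-1-benzofuran-3-ol F8 as a mixture of epimers at the oxirane carbon. Base-induced isomerisation of the epoxide to the allylic alcohol with Et2Al(NC9H18) (diethylaluminium 2,2,6,6-tetramethylpiperidide, toluene, 0 °C), which removes a hydrogen from the methyl group, should give 19.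

Step 13. The acyl group may isomerise from Z to E during activation, or the alkoxide may induce elimination across C2–C3 towards the benzofuran.

The fallback builds the Z alkene on the ester after acylation. It sets out from 20 and comes back at 23. Esterification of 20 with 2-[bis(2,2,2-trifluoroethoxy)phosphoryl]propanoic acid (carbodiimide, CH2Cl2, 0 °C) gives (2R,3R)-2-[3-(acetyloxy)prop-1-en-2-yl]-5-(2-methyl-1,3-dioxolan-2-yl)-6-[(triisopropylsilyl)oxy]-2,3-dihydro-1-benzofuran-3-yl 2-[bis(2,2,2-trifluoroethoxy)phosphoryl]propanoate F9 (both epimers at the phosphorus-bearing carbon). Still–Gennari olefination with acetaldehyde (KN(SiMe3)2, 18-crown-6, THF, −78 °C) should give the Z ester 23.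

## Further compounds

F1 | step 10 | 2-hydroxy-5-(2-methyl-1,3-dioxolan-2-yl)-4-[(triisopropylsilyl)oxy]benzaldehyde | O=Cc1cc(C2(C)OCCO2)c(O[Si](C(C)C)(C(C)C)C(C)C)cc1O
F2 | step 10 | 5-(2-methyl-1,3-dioxolan-2-yl)-2-(2-oxopropoxy)-4-[(triisopropylsilyl)oxy]benzaldehyde | CC(=O)COc1cc(O[Si](C(C)C)(C(C)C)C(C)C)c(C2(C)OCCO2)cc1C=O
F3 | step 10 | 1-[(2S,3R)-3-hydroxy-5-(2-methyl-1,3-dioxolan-2-yl)-6-[(triisopropylsilyl)oxy]-2,3-dihydro-1-benzofuran-2-yl]ethanone | CC(=O)[C@H]1Oc2cc(O[Si](C(C)C)(C(C)C)C(C)C)c(C3(C)OCCO3)cc2[C@H]1O
F4 | step 9 | 2-[4-(methoxymethoxy)-5-{[(2-methylprop-2-en-1-yl)oxy]methyl}-2-[(triisopropylsilyl)oxy]phenyl]-2-methyl-1,3-dioxolane | C=C(C)COCc1cc(C2(C)OCCO2)c(O[Si](C(C)C)(C(C)C)C(C)C)cc1OCOC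
F5 | step 9 | 4-(2-methyl-1,3-dioxolan-2-yl)-2-{[(2-methylprop-2-en-1-yl)oxy]methyl}-5-[(triisopropylsilyl)oxy]phenol | C=C(C)COCc1cc(C2(C)OCCO2)c(O[Si](C(C)C)(C(C)C)C(C)C)cc1O
F6 | step 9 | 2-[4-(ethenyloxy)-5-{[(2-methylprop-2-en-1-yl)oxy]methyl}-2-[(triisopropylsilyl)oxy]phenyl]-2-methyl-1,3-dioxolane | C=COc1cc(O[Si](C(C)C)(C(C)C)C(C)C)c(C2(C)OCCO2)cc1COCC(C)=C
F7 | step 8 | 2-(hydroxymethyl)-4-(2-methyl-1,3-dioxolan-2-yl)-5-[(triisopropylsilyl)oxy]phenol | OCc1cc(C2(C)OCCO2)c(O[Si](C(C)C)(C(C)C)C(C)C)cc1O
F8 | step 11 | (2S,3R)-2-(2-methyloxiran-2-yl)-5-(2-methyl-1,3-dioxolan-2-yl)-6-[(triisopropylsilyl)oxy]-2,3-dihydro-1-benzofuran-3-ol (both epimers at the oxirane carbon) | CC2(CO2)[C@H]1Oc3cc(O[Si](C(C)C)(C(C)C)C(C)C)c(C4(C)OCCO4)cc3[C@H]1O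
F9 | step 13 | (2R,3R)-2-[3-(acetyloxy)prop-1-en-2-yl]-5-(2-methyl-1,3-dioxolan-2-yl)-6-[(triisopropylsilyl)oxy]-2,3-dihydro-1-benzofuran-3-yl 2-[bis(2,2,2-trifluoroethoxy)phosphoryl]propanoate (both epimers at the phosphorus-bearing carbon) | C=C(COC(C)=O)[C@H]1Oc2cc(O[Si](C(C)C)(C(C)C)C(C)C)c(C3(C)OCCO3)cc2[C@H]1OC(=O)C(C)P(=O)(OCC(F)(F)F)OCC(F)(F)F
A1 | alternative 1 | 1-[7-[(tert-butyldimethylsilyl)oxy]-2,2-dimethyl-2H-chromen-6-yl]ethanone | CC(=O)c1cc2C=CC(C)(C)Oc2cc1O[Si](C)(C)C(C)(C)C
A2 | alternative 1 | (3R,4R)-6-acetyl-7-[(tert-butyldimethylsilyl)oxy]-3-hydroxy-2,2-dimethyl-3,4-dihydro-2H-chromen-4-yl (2Z)-2-methylbut-2-enoate | CC1(C)Oc2cc(O[Si](C)(C)C(C)(C)C)c(C(C)=O)cc2[C@@H](OC(=O)/C(C)=C\C)[C@H]1O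
A3 | alternative 1 | (2R,3R)-5-acetyl-6-[(tert-butyldimethylsilyl)oxy]-2-(prop-1-en-2-yl)-2,3-dihydro-1-benzofuran-3-yl (2Z)-2-methylbut-2-enoate | C=C(C)[C@H]1Oc2cc(O[Si](C)(C)C(C)(C)C)c(C(C)=O)cc2[C@H]1OC(=O)/C(C)=C\C
A4 | alternative 2 | (3R)-5-(2-methyl-1,3-dioxolan-2-yl)-6-[(triisopropylsilyl)oxy]-2,3-dihydro-1-benzofuran-3-yl 2-diazo-2-(diethoxyphosphoryl)acetate | CCOP(=O)(OCC)C(=[N+]=[N-])C(=O)O[C@H]1COc2cc(O[Si](C(C)C)(C(C)C)C(C)C)c(C3(C)OCCO3)cc21
A5 | alternative 2 | diethyl [(3R,3aS,8bR)-7-(2-methyl-1,3-dioxolan-2-yl)-2-oxo-6-[(triisopropylsilyl)oxy]-3,3a-dihydro-2H,8bH-furo[3,2-b][1]benzofuran-3-yl]phosphonate (cis-fused) | CCOP(=O)(OCC)[C@H]1C(=O)O[C@@H]2c3cc(C4(C)OCCO4)c(O[Si](C(C)C)(C(C)C)C(C)C)cc3O[C@H]12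
A6 | alternative 3 | 2-[(2S)-5-(2-methyl-1,3-dioxolan-2-yl)-6-[(triisopropylsilyl)oxy]-2,3-dihydro-1-benzofuran-2-yl]prop-2-enoic acid | C=C(C(=O)O)[C@@H]1Cc2cc(C3(C)OCCO3)c(O[Si](C(C)C)(C(C)C)C(C)C)cc2O1
A7 | alternative 3 | (3aR,8bR)-3-methylidene-7-(2-methyl-1,3-dioxolan-2-yl)-6-[(triisopropylsilyl)oxy]-3a,8b-dihydrofuro[3,2-b][1]benzofuran-2(3H)-one (cis-fused) | C=C1C(=O)O[C@@H]2c3cc(C4(C)OCCO4)c(O[Si](C(C)C)(C(C)C)C(C)C)cc3O[C@H]12
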